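Labdane numbering is used (ring A = C1–C5, C10; ring B = C5–C10). Ring A is read as a cyclohexene retron: its C4–C5 edge, with the quaternary C4 carrying the axial homoprenyl group, is a dienophile, and C10(CH3)=C1–C2=C3 is a diene. As both are joined through C6–C9, one Me2AlCl-promoted intramolecular Diels–Alder reaction of an acyclic (2E,8E)-undeca-2,8,10-trienal forms C3–C4 and C5–C10, closes rings A and B together and sets C4, C5 and C10, steered by a syn-aldol C8/C9 pair. The formyl activator later becomes the C4 methyl group, C1=C2 is hydrogenated, and a C8 ketone delivers 7α-OH and the exocyclic methylene.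

Key step: step 11

Remark: α and β refer to labdane numbering with the C10 methyl group (C20) on the β face; C17 is the exocyclic methylene carbon, C18 the α substituent on C4, C11–C16 the side chain on C9. Compounds 1, 2, 5, 9, 10 and all reagents are taken to be commercial.

Step 1
Reactants: 1 trimethyl phosphonoacetate; 2 5-bromo-2-methylpent-2-ene
Product: 4 methyl 2-(dimethoxyphosphoryl)-6-methylhept-5-enoate (racemic), via sodium enolate of trimethyl phosphonoacetate 3 (not isolated)
Conditions: NaH, DMF, 0 °C; then 2, 60 °C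
Reagents that add atoms: none
Why: SN2 C-alkylation of the stabilised phosphonoacetate carbanion with the primary homoallylic bromide installs the 4-methylpent-3-enyl group of C4; the new centre is lost in step 2.

Step 2
Reactants: 5 2,3-dihydrofuran; 4 methyl 2-(dimethoxyphosphoryl)-6-methylhept-5-enoate
Product: 7 methyl (2E)-6-hydroxy-2-(4-methylpent-3-en-1-yl)hex-2-enoate, via tetrahydrofuran-2-ol 6 (not isolated)
Conditions: 5, 0.2 M aq. HCl, 0 °C → rt; then 4, K2CO3, H2O, 40 °C
Reagents that add atoms: none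
Why: acid-catalysed hydration of the enol ether gives the lactol (masked 4-hydroxybutanal), whose open form undergoes Horner–Wadsworth–Emmons olefination; the (E)-enoate (C6 trans to the ester) should be favoured and the minor (Z)-isomer is removed by chromatography.

Step 3
Reactants: 7 methyl (2E)-6-hydroxy-2-(4-methylpent-3-en-1-yl)hex-2-enoate
Product: 8 methyl (2E)-2-(4-methylpent-3-en-1-yl)-6-oxohex-2-enoate
Conditions: TEMPO (10 mol %), PhI(OAc)2, CH2Cl2, rt
Reagents that add atoms: none
Why: nitroxyl-catalysed oxidation of the primary alcohol to the aldehyde (C8) leaves the enoate and the trisubstituted alkene untouched.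

Step 4
Reactants: 9 (4S)-4-benzyl-1,3-thiazolidine-2-thione; 10 hex-5-enoic acid
Product: 11 (4S)-4-benzyl-3-(hex-5-enoyl)-1,3-thiazolidine-2-thione
Conditions: DCC, DMAP (cat.), CH2Cl2, 0 °C → rt
Reagents that add atoms: none
Why: Steglich-type carbodiimide N-acylation attaches the chiral auxiliary to the chain that supplies C10, C9, C11–C13 and C16.

Step 5
Reactants: 11 (4S)-4-benzyl-3-(hex-5-enoyl)-1,3-thiazolidine-2-thione; 8 methyl (2E)-2-(4-methylpent-3-en-1-yl)-6-oxohex-2-enoate
Product: 13 methyl (2E,6R,7S)-7-{[(4S)-4-benzyl-2-thioxo-1,3-thiazolidin-3-yl]carbonyl}-6-hydroxy-2-(4-methylpent-3-en-1-yl)undeca-2,10-dienoate, via trichlorotitanium Z-enolate 12 (not isolated)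
Conditions: TiCl4 (1.05 equiv), i-Pr2NEt (1.1 equiv), N-methyl-2-pyrrolidinone (1 equiv), CH2Cl2, 0 °C; then 8, −78 → 0 °C
Reagents that add atoms: none
Why: titanium enolate aldol addition of an N-acylthiazolidinethione (Crimmins aldol) in its non-chelated mode; the Z-enolate reacts through a Zimmerman–Traxler chair on the face away from the benzyl group and sets C8 (carbinol) and C9 as the 2,3-syn pair.

Step 6
Reactants: 13 aldol adduct
Product: 14 methyl (2E,6R,7S)-7-{[(4S)-4-benzyl-2-thioxo-1,3-thiazolidin-3-yl]carbonyl}-2-(4-methylpent-3-en-1-yl)-6-(triethylsilyloxy)undeca-2,10-dienoate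
Conditions: Et3SiCl, imidazole, DMF, 0 °C → rt
Reagents that add atoms: chlorotriethylsilane, CC[Si](Cl)(CC)CC
Why: silyl ether formation blocks retro-aldol and oxa-Michael pathways and provides the equatorial C8 substituent that later biases the cycloaddition.

Step 7
Reactants: 14 silylated aldol adduct
Product: 15 (2S,3R,6E)-2-(but-3-en-1-yl)-7-(hydroxymethyl)-11-methyl-3-(triethylsilyloxy)dodeca-6,10-dienal
Conditions: i-Bu2AlH (3.5 equiv), CH2Cl2, −78 °C; aq. KNaC4H4O6 work-up
Reagents that add atoms: none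
Why: hydride reduction with i-Bu2AlH cleaves the N-acylthiazolidinethione to the aldehyde through an aluminium hemithioaminal that persists at −78 °C, while the enoate is reduced to the allylic alcohol; C8 and C9 are not touched.

Step 8
Reactants: 15 aldehyde–allylic alcohol
Product: 16 (2E,6R,7R)-7-ethynyl-2-(4-methylpent-3-en-1-yl)-6-(triethylsilyloxy)undeca-2,10-dien-1-ol
Conditions: dimethyl (1-diazo-2-oxopropyl)phosphonate, K2CO3, MeOH, 0 °C → rt
Reagents that add atoms: dimethyl (1-diazo-2-oxopropyl)phosphonate, CC(=O)C(=[N+]=[N-])P(=O)(OC)OC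
Why: Seyferth–Gilbert homologation in the Ohira–Bestmann variant converts the aldehyde into the terminal alkyne (C10≡C1) under mild carbonate conditions that should preserve the C9 centre and the silyl ether.

Step 9
Reactants: 16 alkynyl allylic alcohol
Product: 18 (2E,6R,7R,8E)-7-(but-3-en-1-yl)-8-methyl-2-(4-methylpent-3-en-1-yl)-6-(triethylsilyloxy)undeca-2,8,10-trien-1-ol, via alkenyldimethylalane 17 (not isolated)
Conditions: Me3Al (4 equiv), Cp2ZrCl2 (0.5 equiv), CH2Cl2, 0 °C → rt; then vinyl bromide, ZnCl2 (cat.), Pd(PPh3)4 (5 mol %), THF, rt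
Reagents that add atoms: trimethylaluminium, C[Al](C)C; vinyl bromide, C=CBr
Why: Negishi zirconium-catalysed carboalumination adds CH3 (to C10) and Al (to C1) syn across the alkyne, and Pd(PPh3)4-catalysed cross-coupling of the alkenylalane with vinyl bromide proceeds with retention, giving the diene with C9 trans to C2.

Step 10
Reactants: 18 trienol
Product: 19 (2E,6R,7R,8E)-7-(but-3-en-1-yl)-8-methyl-2-(4-methylpent-3-en-1-yl)-6-(triethylsilyloxy)undeca-2,8,10-trienal
Conditions: MnO2, CH2Cl2, rt
Reagents that add atoms: none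
Why: selective MnO2 oxidation of the allylic alcohol gives the (E)-enal without affecting the diene or the double-bond geometry.

Step 11
Reactants: 19 trienal
Product: 20 trans-octalin aldehyde (Δ1; 4α-CHO; 4β-(4-methylpent-3-en-1-yl); 5α-H; 8α-OSiEt3; 9β-(but-3-en-1-yl); 10β-CH3)
Conditions: Me2AlCl (1.2 equiv), CH2Cl2, −78 → −20 °C
Reagents that add atoms: none
Why: Me2AlCl binds the formyl oxygen, lowers the LUMO of the C4=C5 enal and lets it add suprafacially to the s-cis C10=C1–C2=C3 diene in a concerted, asynchronous intramolecular Diels–Alder reaction in which C5–C10 bonding runs ahead of C3–C4 bonding. The closest known reaction type is the Lewis-acid-catalysed cyclisation of 2-substituted (2E,8E)-undeca-2,8,10-trienals to trans-fused octalin carbaldehydes. Ring A (C1–C5, C10) closes as the cycloaddition ring and ring B (C5–C10) as the tether ring, through a chair-like C5–C6–C7–C8–C9–C10 array. C4 is controlled by the (E)-enal geometry (the homoprenyl group, cis to C6, ends β-axial and the formyl group α), C5 and C10 by the endo transition state (formyl under the diene), which gives the trans ring fusion with 5α-H and 10β-CH3, and the absolute sense by C8 and C9, whose OSiEt3 and butenyl groups are both equatorial in only one of the two chairs. The step needs endo over exo and one diene face over the other, and it has to tolerate the methyl group on the inside of the diene at C10; the aluminium-bound terminal formyl group should secure endo selectivity, the syn-disposed C8/C9 substituents the facial selectivity, and the four-carbon tether the rate.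

Step 12
Reactants: 20 trans-octalin aldehyde
Product: 22 C4-methyl octalin (Δ1; 4α-CH3; 4β-(4-methylpent-3-en-1-yl); 5α-H; 8α-OSiEt3; 9β-(but-3-en-1-yl); 10β-CH3), via hydrazone 21 (not isolated)
Conditions: N2H4·H2O, EtOH, 70 °C; then KOtBu, DMSO, rt
Reagents that add atoms: none
Why: Wolff–Kishner reduction in its room-temperature KOtBu/DMSO variant converts the neopentyl formyl group into the C4 methyl group (C18) under conditions that should spare the alkenes and the silyl ether.

Step 13
Reactants: 22 C4-methyl octalin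
Product: 23 methyl ketone (as 22 but 9β-(3-oxobutyl))
Conditions: PdCl2 (10 mol %), CuCl (1 equiv), O2 (1 atm), DMF/H2O 7:1, rt
Reagents that add atoms: water, O
Why: Tsuji–Wacker oxidation (Markovnikov hydroxypalladation) is selective for the monosubstituted terminal alkene over the 1,2-disubstituted ring alkene and the trisubstituted alkene and gives the C13 methyl ketone.

Step 14
Reactants: 23 methyl ketone
Product: 24 saturated methyl ketone (trans-decalin; 4α-CH3; 4β-(4-methylpent-3-en-1-yl); 5α-H; 8α-OSiEt3; 9β-(3-oxobutyl); 10β-CH3)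
Conditions: H2 (3 atm), RhCl(PPh3)3 (5 mol %), benzene/EtOH, rt
Reagents that add atoms: none
Why: homogeneous hydrogenation with RhCl(PPh3)3 should reduce the cis-disubstituted C1=C2 bond from the open α face and leave the trisubstituted side-chain alkene untouched.

Step 15
Reactants: 24 saturated methyl ketone
Product: 25 ethyl (E)-enoate (as 24 but 9β-[(3E)-5-ethoxy-3-methyl-5-oxopent-3-en-1-yl])
Conditions: (EtO)2P(O)CH2CO2Et, NaH, THF, 0 → 50 °C
Reagents that add atoms: triethyl phosphonoacetate, CCOC(=O)CP(=O)(OCC)OCC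
Why: Horner–Wadsworth–Emmons olefination of the unhindered methyl ketone (the only carbonyl group present) gives the trisubstituted enoate, with the (E)-isomer (ester trans to C12) expected to predominate; the minor (Z)-isomer is separated.

Step 16
Reactants: 25 ethyl (E)-enoate
Product: 27 C8 ketone (trans-decalin; 8-oxo; 9β side chain as in 25), via C8 alcohol 26 (not isolated)
Conditions: CrO3, H2SO4, acetone/H2O, 0 °C
Reagents that add atoms: none
Why: Jones oxidation: the aqueous acid hydrolyses the triethylsilyl ether and chromic acid oxidises the liberated secondary alcohol to the ketone in the same flask; C9 keeps its thermodynamically preferred equatorial side chain.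

Step 17
Reactants: 27 C8 ketone
Product: 29 7α-hydroxy-8-ketone, via potassium enolate 28 (not isolated)
Conditions: KN(SiMe3)2, THF, −78 °C; then 2-(phenylsulfonyl)-3-phenyloxaziridine, −78 °C; AcOH quench
Reagents that add atoms: 2-(phenylsulfonyl)-3-phenyloxaziridine, O=S(=O)(c1ccccc1)N1OC1c1ccccc1
Why: kinetic deprotonation at the C7 methylene (C9 is tertiary and hindered) followed by Davis oxidation of the enolate; oxygen is delivered axially on the α face, anti to the C10 methyl group, giving 7α-OH.

Step 18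
Reactants: 29 7α-hydroxy-8-ketone
Product: 30 ethyl ester of the target (7α-OH; 8(17)-methylidene)
Conditions: Zn, CH2Br2, TiCl4, THF/CH2Cl2, 0 °C → rt
Reagents that add atoms: dibromomethane, BrCBr
Why: Takai–Lombardo methylenation is non-basic, so the hindered α-hydroxy ketone should be converted into the exocyclic methylene without epimerisation at C7 or C9 and without attack on the ester.

Step 19
Reactants: 30 ethyl ester of the target
Product: 31 target CNP0169778.1
Conditions: LiOH, THF/MeOH/H2O, 40 °C; then 1 M HCl to pH 4, 0 °C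
Reagents that add atoms: lithium hydroxide, [Li+].[OH-]
Why: saponification of the ethyl ester and mild acidification give the free (E)-enoic acid; no stereocentre or alkene geometry is affected.

Compound list
1 | trimethyl phosphonoacetate | COC(=O)CP(=O)(OC)OC | starting material
2 | 5-bromo-2-methylpent-2-ene | CC(C)=CCCBr | starting material
3 | sodium enolate of trimethyl phosphonoacetate | [Na+].COC(=O)[CH-]P(=O)(OC)OC | intermediate (not isolated)
4 | methyl 2-(dimethoxyphosphoryl)-6-methylhept-5-enoate (racemic) | COC(=O)C(CCC=C(C)C)P(=O)(OC)OC | intermediate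
5 | 2,3-dihydrofuran | C1=COCC1 | starting material
6 | tetrahydrofuran-2-ol (racemic lactol) | OC1CCCO1 | intermediate (not isolated)
7 | methyl (2E)-6-hydroxy-2-(4-methylpent-3-en-1-yl)hex-2-enoate | COC(=O)/C(CCC=C(C)C)=C/CCCO | intermediate
8 | methyl (2E)-2-(4-methylpent-3-en-1-yl)-6-oxohex-2-enoate | COC(=O)/C(CCC=C(C)C)=C/CCC=O | intermediate
9 | (4S)-4-benzyl-1,3-thiazolidine-2-thione | S=C1N[C@@H](Cc2ccccc2)CS1 | starting material
10 | hex-5-enoic acid | C=CCCCC(=O)O | starting material
11 | (4S)-4-benzyl-3-(hex-5-enoyl)-1,3-thiazolidine-2-thione | C=CCCCC(=O)N1[C@@H](Cc2ccccc2)CSC1=S | intermediate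
12 | trichlorotitanium (Z)-enolate of 11 | C=CCC/C=C(\O[Ti](Cl)(Cl)Cl)N1[C@@H](Cc2ccccc2)CSC1=S | intermediate (not isolated)
13 | methyl (2E,6R,7S)-7-{[(4S)-4-benzyl-2-thioxo-1,3-thiazolidin-3-yl]carbonyl}-6-hydroxy-2-(4-methylpent-3-en-1-yl)undeca-2,10-dienoate | C=CCC[C@H](C(=O)N1[C@@H](Cc2ccccc2)CSC1=S)[C@H](O)CC/C=C(\CCC=C(C)C)/C(=O)OC | intermediate
14 | methyl (2E,6R,7S)-7-{[(4S)-4-benzyl-2-thioxo-1,3-thiazolidin-3-yl]carbonyl}-2-(4-methylpent-3-en-1-yl)-6-(triethylsilyloxy)undeca-2,10-dienoate | C=CCC[C@H](C(=O)N1[C@@H](Cc2ccccc2)CSC1=S)[C@H](O[Si](CC)(CC)CC)CC/C=C(\CCC=C(C)C)/C(=O)OC | intermediate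
15 | (2S,3R,6E)-2-(but-3-en-1-yl)-7-(hydroxymethyl)-11-methyl-3-(triethylsilyloxy)dodeca-6,10-dienal | C=CCC[C@H](C=O)[C@H](O[Si](CC)(CC)CC)CC/C=C(\CCC=C(C)C)/CO | intermediate
16 | (2E,6R,7R)-7-ethynyl-2-(4-methylpent-3-en-1-yl)-6-(triethylsilyloxy)undeca-2,10-dien-1-ol | C=CCC[C@H](C#C)[C@H](O[Si](CC)(CC)CC)CC/C=C(\CCC=C(C)C)/CO | intermediate
17 | (E)-alkenyldimethylalane from 16 (C1–AlMe2, C10–CH3 cis; drawn as its dimethylaluminium alkoxide) | C=CCC[C@H](/C(C)=C/[Al](C)C)[C@H](O[Si](CC)(CC)CC)CC/C=C(\CCC=C(C)C)/CO[Al](C)C | intermediate (not isolated)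
18 | (2E,6R,7R,8E)-7-(but-3-en-1-yl)-8-methyl-2-(4-methylpent-3-en-1-yl)-6-(triethylsilyloxy)undeca-2,8,10-trien-1-ol | C=CCC[C@H](/C(C)=C/C=C)[C@H](O[Si](CC)(CC)CC)CC/C=C(\CCC=C(C)C)/CO | intermediate
19 | (2E,6R,7R,8E)-7-(but-3-en-1-yl)-8-methyl-2-(4-methylpent-3-en-1-yl)-6-(triethylsilyloxy)undeca-2,8,10-trienal | C=CCC[C@H](/C(C)=C/C=C)[C@H](O[Si](CC)(CC)CC)CC/C=C(\CCC=C(C)C)/C=O | intermediate
20 | trans-octalin aldehyde (Δ1; 4α-CHO; 4β-(4-methylpent-3-en-1-yl); 5α-H; 8α-OSiEt3; 9β-(but-3-en-1-yl); 10β-CH3) | [C@@H]1(O[Si](CC)(CC)CC)CC[C@H]2[C@@](C=O)(CCC=C(C)C)CC=C[C@]2(C)[C@H]1CCC=C | intermediate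
21 | (E)-hydrazone of 20 (C4–CH=N–NH2) | [C@@H]1(O[Si](CC)(CC)CC)CC[C@H]2[C@@](/C=N/N)(CCC=C(C)C)CC=C[C@]2(C)[C@H]1CCC=C | intermediate (not isolated)
22 | C4-methyl octalin (Δ1; 4α-CH3; 4β-(4-methylpent-3-en-1-yl); 5α-H; 8α-OSiEt3; 9β-(but-3-en-1-yl); 10β-CH3) | [C@@H]1(O[Si](CC)(CC)CC)CC[C@H]2[C@@](C)(CCC=C(C)C)CC=C[C@]2(C)[C@H]1CCC=C | intermediate
23 | methyl ketone (as 22 but 9β-(3-oxobutyl)) | [C@@H]1(O[Si](CC)(CC)CC)CC[C@H]2[C@@](C)(CCC=C(C)C)CC=C[C@]2(C)[C@H]1CCC(C)=O | intermediate
24 | saturated methyl ketone (trans-decalin; 4α-CH3; 4β-(4-methylpent-3-en-1-yl); 5α-H; 8α-OSiEt3; 9β-(3-oxobutyl); 10β-CH3) | [C@@H]1(O[Si](CC)(CC)CC)CC[C@H]2[C@@](C)(CCC=C(C)C)CCC[C@]2(C)[C@H]1CCC(C)=O | intermediate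
25 | ethyl (E)-enoate (as 24 but 9β-[(3E)-5-ethoxy-3-methyl-5-oxopent-3-en-1-yl]) | [C@@H]1(O[Si](CC)(CC)CC)CC[C@H]2[C@@](C)(CCC=C(C)C)CCC[C@]2(C)[C@H]1CC/C(C)=C/C(=O)OCC | intermediate
26 | C8 alcohol (as 25 but 8α-OH) | [C@@H]1(O)CC[C@H]2[C@@](C)(CCC=C(C)C)CCC[C@]2(C)[C@H]1CC/C(C)=C/C(=O)OCC | intermediate (not isolated)
27 | C8 ketone (as 25 but 8-oxo) | O=C1CC[C@H]2[C@@](C)(CCC=C(C)C)CCC[C@]2(C)[C@H]1CC/C(C)=C/C(=O)OCC | intermediate
28 | potassium C7=C8 enolate of 27 | [K+].[O-]C1=CC[C@H]2[C@@](C)(CCC=C(C)C)CCC[C@]2(C)[C@H]1CC/C(C)=C/C(=O)OCC | intermediate (not isolated)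
29 | 7α-hydroxy-8-ketone | O=C1[C@H](O)C[C@H]2[C@@](C)(CCC=C(C)C)CCC[C@]2(C)[C@H]1CC/C(C)=C/C(=O)OCC | intermediate
30 | ethyl ester of the target (7α-OH; 8(17)-methylidene) | C=C1[C@H](O)C[C@H]2[C@@](C)(CCC=C(C)C)CCC[C@]2(C)[C@H]1CC/C(C)=C/C(=O)OCC | intermediate
31 | CNP0169778.1: (2E)-3-methyl-5-[7α-hydroxy-4α,10β-dimethyl-4β-(4-methylpent-3-en-1-yl)-8-methylidene-5αH-decalin-9β-yl]pent-2-enoic acid (labdane numbering; 10S) | C=C1[C@H](O)C[C@H]2[C@@](C)(CCC=C(C)C)CCC[C@]2(C)[C@H]1CC/C(C)=C/C(=O)O | target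

Total step count: 19. Longest linear sequence: 18 steps (steps 1–3, then 5–19; step 4 is a one-step side branch).

Steps most likely to fail

Step 11 (key step). The methyl group on the inside of the diene at C10 may slow the cycloaddition and erode endo/exo control, so that cis-fused adduct forms. The Lewis acid may also divert the substrate into a carbonyl–ene cyclisation of the formyl group onto the homoprenyl alkene. The fallback replaces aldehyde activation by an ionic Diels–Alder reaction of an acetal. It sets out from 19, which with 1,2-bis(trimethylsilyloxy)ethane and catalytic TMSOTf (CH2Cl2, −78 °C) should give the 2-alkenyl-1,3-dioxolane F1. Further TMSOTf (−78 → −40 °C) ionises the acetal to a 2-alkoxyallyl cation, a much stronger dienophile whose (E)-form is the thermodynamic one, and ring closure should give the dioxolane of the adduct F2. PPTS in wet acetone then frees the aldehyde and the route is rejoined at 20.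

Step 7. Chemoselectivity of the double reduction may be lost: the aluminium hemithioaminal may be reduced further to the primary alcohol, or the ester may be reduced incompletely. The fallback separates the redox events and sets out from 14. NaBH4 (THF/EtOH, 0 °C) removes the auxiliary and gives the primary alcohol F3 with the ester intact. TEMPO/PhI(OAc)2 oxidation gives the aldehyde F4, and Ohira–Bestmann homologation gives the alkynyl ester F5. Reduction of the ester with i-Bu2AlH (CH2Cl2, −78 °C) rejoins the route at 16.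

Step 17. The amide base may deprotonate the enoate at its γ position in competition with the ketone, and facial control of the hydroxylation may be incomplete. The fallback is a Rubottom oxidation through a silyl enol ether made by soft enolisation, setting out from 27. TMSOTf/Et3N (CH2Cl2, 0 °C) should enolise only the ketone and give the C7=C8 trimethylsilyl enol ether F6. mCPBA (1 equiv, NaHCO3, CH2Cl2, −20 °C) should epoxidise the electron-rich enol ether on the α face in preference to the trisubstituted alkene, and silyl migration gives the 7α-silyloxy ketone F7. Aqueous citric acid in MeOH removes the silyl group and the route is rejoined at 29.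

Further compounds
F1 | step 11 | 1,3-dioxolane acetal of trienal 19 (same configuration) | C=CCC[C@H](/C(C)=C/C=C)[C@H](O[Si](CC)(CC)CC)CC/C=C(\CCC=C(C)C)/C1OCCO1
F2 | step 11 | 1,3-dioxolane acetal of adduct 20 (C4α-dioxolanyl) | [C@@H]1(O[Si](CC)(CC)CC)CC[C@H]2[C@@](C3OCCO3)(CCC=C(C)C)CC=C[C@]2(C)[C@H]1CCC=C
F3 | step 7 | methyl (2E,6R,7R)-7-(hydroxymethyl)-2-(4-methylpent-3-en-1-yl)-6-(triethylsilyloxy)undeca-2,10-dienoate | C=CCC[C@H](CO)[C@H](O[Si](CC)(CC)CC)CC/C=C(\CCC=C(C)C)/C(=O)OC
F4 | step 7 | methyl (2E,6R,7S)-7-formyl-2-(4-methylpent-3-en-1-yl)-6-(triethylsilyloxy)undeca-2,10-dienoate | C=CCC[C@H](C=O)[C@H](O[Si](CC)(CC)CC)CC/C=C(\CCC=C(C)C)/C(=O)OC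
F5 | step 7 | methyl (2E,6R,7R)-7-ethynyl-2-(4-methylpent-3-en-1-yl)-6-(triethylsilyloxy)undeca-2,10-dienoate | C=CCC[C@H](C#C)[C@H](O[Si](CC)(CC)CC)CC/C=C(\CCC=C(C)C)/C(=O)OC
F6 | step 17 | C7=C8 trimethylsilyl enol ether of 27 | C[Si](C)(C)OC1=CC[C@H]2[C@@](C)(CCC=C(C)C)CCC[C@]2(C)[C@H]1CC/C(C)=C/C(=O)OCC
F7 | step 17 | 7α-(trimethylsilyloxy)-8-ketone | O=C1[C@H](O[Si](C)(C)C)C[C@H]2[C@@](C)(CCC=C(C)C)CCC[C@]2(C)[C@H]1CC/C(C)=C/C(=O)OCC
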